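- The amber, grey and violet runs show how a closed flask fills with target, and from them we carry one quantity: how strongly the enzyme turns on target compared with starting material.

common to all: precatalyst 4.8 µM

| run | starting material | remark | time |
|---|---|---|---|
| amber | 10 mM | run made earlier |  |
| grey | 5 mM | run made earlier |  |
| violet | 20 mM | run made earlier |  |
| dawn | 10 mM (fed, over 2.00 d) | all but starting material at the start; starting material goes in evenly over 2.00 d, the run ends at 2.5 d | 2.5 d |
| summer | 10 mM | one stirred flow tank at steady state, fed with the mixture as stated, mean residence time 2.5 d |  |
| winter | 10 mM | a closed flask charged with all of it at once and left for 2.5 d | 2.5 d |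

amber run (percent of the starting material charged)

| time / h | target / % | over-reaction product / % |
|---|---|---|
| 3.00 | 0.3 | 0 |
| 6.00 | 0.4 | 0.4 |
| 15.0 | 1.3 | 0 |
| 40.0 | 5.6 | 0.3 |

grey run (percent of the starting material charged)

| time / d | target / % | over-reaction product / % |
|---|---|---|
| 0.208 | 0.9 | 0 |
| 0.500 | 1.3 | 0.7 |
| 1.04 | 4.3 | 0 |
| 2.50 | 20.2 | 1.7 |

violet run (percent of the starting material charged)

| time / d | target / % | over-reaction product / % |
|---|---|---|
| 0.333 | 0.4 | 0.9 |
| 0.833 | 1.0 | 0 |
| 1.67 | 2.4 | 0.4 |
| 2.50 | 4.7 | 0.6 |

(scatter of a reading: 0.5 percentage points)

- the stated concentrations are those of everything mixed, before any reaction; amounts are the same in each set-up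
- steps under discussion: enzyme -> spent catalyst; starting material + enzyme -> target + enzyme; enzyme + target -> enzyme + over-reaction product; precatalyst -> enzyme
- the feed brings no volume worth counting
- the earlier runs were made in a closed, stirred flask

1. the set-up with the highest share of target in all that became target or over-reaction product, at the outlet or at the end ("none" if the first two lie within 2 percentage points) (dawn / summer / winter / none)
2. share of target in all that became target or over-reaction product, at the outlet or at the end, dawn
3. share of target in all that became target or over-reaction product, at the outlet or at the end, summer
4. share of target in all that became target or over-reaction product, at the outlet or at the end, winter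

- The curve of all that has reacted starts at 0.208 mM/d in the amber run up to 15.0 h. It then averages 0.442 mM/d up to 40.0 h, and the grey run gives 0.603 mM/d between 1.04 d and 2.50 d. So it bends upward, which we read as precatalyst turning into enzyme.
- At 2.50 d the grey run has converted 1.09 mM and the violet run 1.06 mM, although violet's charge is larger. The rate is therefore zero-order in starting material, and we take 1.08 mM for the winter flask, nearly all of it counted as target.
- With the target rate indifferent to starting material, we take over-reaction product made per target made as a constant times the target present at that moment. In a closed flask the target climbs from zero, so the average over the target made is half its end value, whatever the pace of the curve.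
- The grey run's end readings then give the competition number 0.167 /mM, our name for this selectivity factor: over-reaction product made per target made, for each mM of target present. It is a reading, and its over-reaction product scatters by 29.4 %.
- We reckon the winter flask at 91.8 %. The dawn flask's steady feed of 5.00 mM/d is faster than the grey run's rate, so starting material builds up in it, and with a rate indifferent to starting material we put dawn at the same figure. The summer tank makes its target at the outlet level of target, twice the closed average, which gives 84.8 % at the same conversion, so our best is none.
- The forecast, higher than our figures , gave 95 % for dawn, 92.7 % for summer, 96.1 % for winter and best none: “Winter and dawn lie within 2 points, so the answer is none.”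
- The flasks give 96.9 % for dawn, 94.5 % for summer, 96.9 % for winter and best none.

    enzyme → spent catalyst (k = 5.60 × 10⁻⁴ /min)
    starting material + enzyme → target + enzyme, rate k2*[starting material]*[enzyme]/(1 + ([starting material]/Km2) + ([starting material]/Ksi2)^2) (0.410 mM, 6.00 mM, k = 1300 /M/min)
    enzyme + target → enzyme + over-reaction product (k = 28.0 /M/min)
    precatalyst → enzyme (k = 1.60 × 10⁻⁴ /min)

- The summer flask's over-reaction product per target is twice the winter flask's. With the summer flask's 9.18 % of target, the competition number read from the grey run gives 1.40 % of over-reaction product, and that flask holds 0.538 %.

The readings come from a simulation with made-up constants; scatter was added.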